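Numbering used for the same atoms in every precursor: bicyclo[3.3.1]nonane core with bridgeheads C1 (next to the quaternary C8) and C5, enolised dione C2–C4, geranyl-bearing C7, bridging ketone C9.
Retrosynthesis: cut C3–aroyl, C1–prenyl and C5–prenyl (lithiations of a methyl enol ether), then undo a 1,2-shift of C8 from C9 to C1; this turns the ketone ring (C1, C8, C7, C6, C5, C9) into a cyclopentane (C9, C8, C7, C6, C5) cis-fused along C5–C9 to a cyclohexane-1,3-dione (C9, C1, C2, C3, C4, C5) with OH on C9.
That hydrindanol is cut at C4–C5 and C1–C9 into diketene and a 2,2,3-trisubstituted cyclopentanone, which goes back (C8–homoprenyl, C8–methyl, C7–H) to 3-geranylcyclopent-2-enone, made from cyclopent-2-enone and geranyl bromide through a β-sulfonyl ketal.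
Forward ring order: cyclopentane first, dione ring second (acylation–aldol annulation), then oxidative ring expansion of the cyclopentane to the bridged cyclohexanone, then two prenyl groups and the aroyl group.
Feature that makes the event possible: the ring-fusion alkoxide carbon C9 lies between the quaternary C8 and the α'-carbon C1 of the 1,3-dione, so two-electron oxidation of the dione makes C1 electrophilic next to an axial, electron-rich C9–C8 bond.
Stereochemistry: C7 from an enantioselective copper hydride conjugate reduction, C8 by enolate alkylation anti to the C7 chain, the ring fusion under control of C7/C8, C1 and C5 from the bridged skeleton (retentive shift, retentive bridgehead alkylations).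

Key step: step 9

Remark: geranyl = (2E)-3,7-dimethylocta-2,6-dien-1-yl, homoprenyl = 4-methylpent-3-en-1-yl, prenyl = 3-methylbut-2-en-1-yl; enols and enol ethers are each written as one tautomer or regioisomer.
Remark: (R)-p-tol-BINAP is written in step 5 by analogy with simple 3-alkylcyclopent-2-enones; the ligand antipode that delivers the (3S) centre is the one to be used.

Step 1
Reactants: 1 cyclopent-2-en-1-one
Product: 2 rac-3-(phenylsulfonyl)cyclopentan-1-one
Conditions: PhSO2Na, AcOH, EtOH/H2O, rt
Reagents that add atoms: sodium benzenesulfinate, [Na+].[O-]S(=O)c1ccccc1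
Why: Sulfa-Michael (conjugate) addition of benzenesulfinic acid, formed in the flask, to the enone gives the β-sulfonyl ketone and installs the group that later turns C7 into a carbanion site; the stereocentre formed is racemic and is erased in step 4.

Step 2
Reactants: 2 rac-3-(phenylsulfonyl)cyclopentan-1-one
Product: 3 rac-7-(phenylsulfonyl)-1,4-dioxaspiro[4.4]nonane
Conditions: HOCH2CH2OH, TsOH (cat.), benzene, reflux with azeotropic removal of water
Reagents that add atoms: ethane-1,2-diol, OCCO
Why: Acid-catalysed ketalisation masks the ketone so that base in step 3 can only remove the α-sulfonyl proton and cannot trigger β-elimination of sulfinate.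

Step 3
Reactants: 3 rac-7-(phenylsulfonyl)-1,4-dioxaspiro[4.4]nonane; 4 geranyl bromide
Product: 5 rac-7-geranyl-7-(phenylsulfonyl)-1,4-dioxaspiro[4.4]nonane
Conditions: n-BuLi, THF, −78 °C; then 4, −78 °C to rt
Reagents that add atoms: none
Why: The α-sulfonyl carbanion is alkylated by the primary allylic bromide in an SN2 reaction, which forms the C7–geranyl bond with the E geometry of the bromide untouched (sulfone alkylation).

Step 4
Reactants: 5 rac-7-geranyl-7-(phenylsulfonyl)-1,4-dioxaspiro[4.4]nonane
Product: 7 3-geranylcyclopent-2-en-1-one, via sulfonyl ketone 6 (not isolated)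
Conditions: 1 M HCl, THF, rt; then Et3N, CH2Cl2, 0 °C to rt
Reagents that add atoms: water, O
Why: Ketal hydrolysis frees the β-sulfonyl ketone 6, which loses benzenesulfinate by E1cB elimination with Et3N, so that the sulfone has served as a β-acyl vinyl anion equivalent and the β-geranyl enone results.

Step 5
Reactants: 7 3-geranylcyclopent-2-en-1-one
Product: 9 (2S,3S)-3-geranyl-2-methylcyclopentan-1-one, via diphenylsilyl enol ether 8 (not isolated)
Conditions: CuCl (5 mol %), NaOtBu (5 mol %), (R)-p-tol-BINAP (5 mol %), Ph2SiH2, toluene, 0 °C; then MeI, Bu4N[Ph3SiF2], THF, rt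
Reagents that add atoms: iodomethane, CI
Why: Copper hydride-catalysed asymmetric conjugate reduction of a β-alkyl cyclopentenone sets C7 (ring C3, S) by ligand-controlled hydride delivery to one enone face and leaves the regiodefined silyl enol ether 8, whose fluoride-triggered methylation anti to the C3 chain should give mainly the trans ketone (the C2 centre is levelled again in step 6).

Step 6
Reactants: 9 (2S,3S)-3-geranyl-2-methylcyclopentan-1-one
Product: 10 trimethyl{[(3S)-3-geranyl-2-methylcyclopent-1-en-1-yl]oxy}silane
Conditions: Me3SiCl, Et3N, DMF, 120 °C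
Reagents that add atoms: chlorotrimethylsilane, C[Si](C)(C)Cl
Why: Silylation under equilibrating conditions is expected to give mainly the more substituted (tetrasubstituted) silyl enol ether, which prepares regioselective quaternisation of C8; any C5 isomer is removed after step 7.

Step 7
Reactants: 10 trimethyl{[(3S)-3-geranyl-2-methylcyclopent-1-en-1-yl]oxy}silane; 11 5-bromo-2-methylpent-2-ene
Product: 12 (2S,3S)-3-geranyl-2-methyl-2-(4-methylpent-3-en-1-yl)cyclopentan-1-one
Conditions: MeLi, THF, 0 °C; then HMPA, 11, Bu4NI (cat.), −78 °C to rt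
Reagents that add atoms: none
Why: MeLi cleaves the silyl enol ether to the lithium enolate without equilibration and SN2 alkylation occurs on the face anti to the adjacent geranyl group, which sets the quaternary C8 (S) with homoprenyl trans and methyl cis to geranyl (enolate alkylation).

Step 8
Reactants: 12 (2S,3S)-3-geranyl-2-methyl-2-(4-methylpent-3-en-1-yl)cyclopentan-1-one; 13 diketene
Product: 15 cis-fused hydrindanol dione, via acetoacetyl ketone 14 (not isolated)
Conditions: lithium 2,2,6,6-tetramethylpiperidide, THF, −78 °C; then 13, −78 to 0 °C; aq. NH4Cl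
Reagents that add atoms: none
Why: The only possible enolate (C5, since C8 is quaternary) is C-acylated by diketene, the ring-opened methyl ketone enolate adds to the flanking ring ketone (acylation–aldol annulation, 6-exo-trig aldol closure) anti to the pseudo-axial C8 methyl, and the epimerisable C5 settles in the cis ring fusion, so that C1 and C4 lie on the homoprenyl face and the C9 hydroxyl on the methyl face.

Step 9
Reactants: 15 cis-fused hydrindanol dione
Product: 17 bicyclo[3.3.1]nonane trione with both bridgeheads unsubstituted, via iodonium ylide 16 (not isolated)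
Conditions: PhI(OAc)2, KOH, MeOH, 0 °C; then 1 M HCl (work-up)
Reagents that add atoms: none
Why: KOH/MeOH converts the cyclic 1,3-dione into its enolate, PhI(OAc)2 oxidises C3 to the phenyliodonium ylide 16, and loss of iodobenzene from the C1-enolised α-iodonio ketone leaves an oxyallyl cation (C1–C2–C3) whose C1 end is bonded to the ring-fusion alkoxide carbon C9. The C9–C8 bond, axial on the dione ring because of the cis ring fusion and pushed by the C9 alkoxide, then shifts from C9 to C1 (vinylogous semipinacol 1,2-shift), so that C9 becomes the bridging ketone and the cyclopentane (C9, C8, C7, C6, C5) grows into the cyclohexanone (C1, C8, C7, C6, C5, C9) of the bicyclo[3.3.1]nonane. The closest known reaction types are the semipinacol ring expansion of β-hydroxy α-halo ketones, the oxidative 1,2-shifts that trivalent iodine reagents induce in enolisable ketones in basic methanol, and the oxidative ring expansion of diketene-annulated cyclopentanones to bridged acylphloroglucinol cores. No ring is closed by cyclisation: the six-membered ring arises by a suprafacial 1,2-alkyl shift through a three-centre transition state, and it is bridged from the outset because C1 and C5 are already joined through C2–C4. C8 migrates with retention and the new bridgehead C1 can form only with its bond to C8 on the face that the fused ring dictates, so C1, C5, C7 and C8 emerge in the relative configuration of the target while the C9 carbinol centre is lost. The step needs migration of C8 rather than of the ring carbon C5 and oxidation of the dione rather than of the three trisubstituted alkenes: C8 is an electron-rich quaternary carbon aligned with the C1 p-orbital whereas C5 is held near the nodal plane of the dione π-system, and PhI(OAc)2 in basic methanol attacks the dione enolate far faster than isolated alkenes.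

Step 10
Reactants: 17 bicyclo[3.3.1]nonane trione with both bridgeheads unsubstituted
Product: 18 4-methoxy enol ether of the trione
Conditions: Me3SiCHN2, MeOH/toluene, 0 °C to rt
Reagents that add atoms: (trimethylsilyl)diazomethane, C[Si](C)(C)C=[N+]=[N-]
Why: Diazomethane released from Me3SiCHN2 by methanol O-methylates the vinylogous acid, by expectation mainly at O4, the oxygen remote from the quaternary C8, which leaves the C2 ketone next to C1–H; the 2-methoxy regioisomer would be separated and recycled by hydrolysis.

Step 11
Reactants: 18 4-methoxy enol ether of the trione; 19 prenyl bromide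
Product: 20 5-prenyl enol ether
Conditions: LiN(iPr)2, THF, −78 °C; then 19, −78 to −30 °C
Reagents that add atoms: none
Why: Kinetic bridgehead lithiation by the lithium amide is expected at the accessible C5–H (α to the C9 ketone) and not at C1–H, which is screened by the quaternary C8, and the pyramidal bridgehead carbanion is alkylated by prenyl bromide with retention (bridgehead lithiation–alkylation); should C1 react first, step 12 would still lead to the same diprenyl compound.

Step 12
Reactants: 20 5-prenyl enol ether; 19 prenyl bromide
Product: 23 1,5-diprenyl enol ether, via C3-silyl enol ether 21 (not isolated), via C3-silyl diprenyl enol ether 22 (not isolated)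
Conditions: Me3SiCl, lithium 2,2,6,6-tetramethylpiperidide (1.1 equiv), THF, −78 °C; then lithium 2,2,6,6-tetramethylpiperidide (2 equiv), −78 °C; 19, −78 to −30 °C; then Bu4NF, THF, 0 °C
Reagents that add atoms: none
Why: Silylation of the vinylic C3 in the flask blocks that position, the second charge of hindered lithium amide then removes the remaining bridgehead C1–H flanked by the C2 and C9 carbonyls, prenyl bromide alkylates the bridgehead carbanion with retention and fluoride finally removes the C3 silyl group (bridgehead lithiation–alkylation with a temporary silyl block).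

Step 13
Reactants: 24 3-acetoxybenzoic acid
Product: 25 3-acetoxybenzoyl chloride
Conditions: (COCl)2, DMF (cat.), CH2Cl2, 0 °C to rt
Reagents that add atoms: oxalyl chloride, O=C(Cl)C(Cl)=O
Why: The chloroiminium salt formed from oxalyl chloride and DMF converts the acid into its chloride under conditions that leave the aryl acetate intact (acid chloride formation).

Step 14
Reactants: 23 1,5-diprenyl enol ether; 25 3-acetoxybenzoyl chloride
Product: 26 3-(3-acetoxybenzoyl) enol ether
Conditions: lithium 2,2,6,6-tetramethylpiperidide, THF, −78 °C; then 25, −78 to 0 °C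
Reagents that add atoms: none
Why: The vinylic C3–H of the β-methoxy enone is lithiated by the hindered lithium amide and the vinyllithium is C-acylated by the acid chloride, which installs the aroyl group without creating a stereocentre (α-lithiation–acylation of a vinylogous ester).

Step 15
Reactants: 26 3-(3-acetoxybenzoyl) enol ether
Product: 27 CNP0285073.1
Conditions: LiOH, 1,4-dioxane/H2O, 90 °C; then 1 M HCl to pH 3
Reagents that add atoms: lithium hydroxide, [Li+].[OH-]
Why: Hydroxide adds to C4 of the β-methoxy enone and expels methoxide (addition–elimination) and saponifies the aryl acetate, which frees the enolised triketone and the phenol in one operation; none of the four stereocentres is enolisable, so none is scrambled.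

Compound list
1 | cyclopent-2-en-1-one | O=C1C=CCC1 | starting material
2 | rac-3-(phenylsulfonyl)cyclopentan-1-one | O=C1CCC(C1)S(=O)(=O)c1ccccc1 | intermediate
3 | rac-7-(phenylsulfonyl)-1,4-dioxaspiro[4.4]nonane | O=S(=O)(c1ccccc1)C1CCC2(C1)OCCO2 | intermediate
4 | geranyl bromide, (2E)-1-bromo-3,7-dimethylocta-2,6-diene | CC(C)=CCC/C(C)=C/CBr | starting material
5 | rac-7-geranyl-7-(phenylsulfonyl)-1,4-dioxaspiro[4.4]nonane | CC(C)=CCC/C(C)=C/CC1(S(=O)(=O)c2ccccc2)CCC2(C1)OCCO2 | intermediate
6 | rac-3-geranyl-3-(phenylsulfonyl)cyclopentan-1-one | CC(C)=CCC/C(C)=C/CC1(S(=O)(=O)c2ccccc2)CCC(=O)C1 | intermediate (not isolated)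
7 | 3-geranylcyclopent-2-en-1-one | CC(C)=CCC/C(C)=C/CC1=CC(=O)CC1 | intermediate
8 | {[(3S)-3-geranylcyclopent-1-en-1-yl]oxy}diphenylsilane | CC(C)=CCC/C(C)=C/C[C@@H]1CCC(O[SiH](c2ccccc2)c2ccccc2)=C1 | intermediate (not isolated)
9 | (2S,3S)-3-geranyl-2-methylcyclopentan-1-one (trans) | CC(C)=CCC/C(C)=C/C[C@@H]1CCC(=O)[C@H]1C | intermediate
10 | trimethyl{[(3S)-3-geranyl-2-methylcyclopent-1-en-1-yl]oxy}silane | CC(C)=CCC/C(C)=C/C[C@@H]1CCC(O[Si](C)(C)C)=C1C | intermediate
11 | 5-bromo-2-methylpent-2-ene | CC(C)=CCCBr | starting material
12 | (2S,3S)-3-geranyl-2-methyl-2-(4-methylpent-3-en-1-yl)cyclopentan-1-one (homoprenyl trans to geranyl) | CC(C)=CCC/C(C)=C/C[C@@H]1CCC(=O)[C@@]1(C)CCC=C(C)C | intermediate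
13 | diketene, 4-methylideneoxetan-2-one | C=C1CC(=O)O1 | starting material
14 | 5-acetoacetyl derivative of 12 (1-(cyclopentanon-2-yl)butane-1,3-dione; acyl group on the homoprenyl face) | CC(C)=CCC/C(C)=C/C[C@@H]1C[C@@H](C(=O)CC(C)=O)C(=O)[C@@]1(C)CCC=C(C)C | intermediate (not isolated)
15 | cis-fused 2-geranyl-7a-hydroxy-1-methyl-1-(4-methylpent-3-en-1-yl)hexahydro-1H-indene-4,6(5H)-dione (ring-fusion OH anti to homoprenyl, ring-fusion H syn to geranyl) | CC(C)=CCC/C(C)=C/C[C@@H]1C[C@H]2C(=O)CC(=O)C[C@@]2(O)[C@@]1(C)CCC=C(C)C | intermediate
16 | phenyliodonium ylide of 15 at C5 of the indane (C3 of the core numbering) | CC(C)=CCC/C(C)=C/C[C@@H]1C[C@H]2C(=O)[C-]([I+]c3ccccc3)C(=O)C[C@@]2(O)[C@@]1(C)CCC=C(C)C | intermediate (not isolated)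
17 | 7-geranyl-4-hydroxy-8-methyl-8-(4-methylpent-3-en-1-yl)bicyclo[3.3.1]non-3-ene-2,9-dione (geranyl anti, homoprenyl syn to the C2–C4 bridge) | CC(C)=CCC/C(C)=C/C[C@@H]1C[C@@H]2C(=O)[C@@H](C(=O)C=C2O)[C@@]1(C)CCC=C(C)C | intermediate
18 | 7-geranyl-4-methoxy-8-methyl-8-(4-methylpent-3-en-1-yl)bicyclo[3.3.1]non-3-ene-2,9-dione | CC(C)=CCC/C(C)=C/C[C@@H]1C[C@@H]2C(=O)[C@@H](C(=O)C=C2OC)[C@@]1(C)CCC=C(C)C | intermediate
19 | prenyl bromide, 1-bromo-3-methylbut-2-ene | CC(C)=CCBr | starting material
20 | 7-geranyl-4-methoxy-8-methyl-8-(4-methylpent-3-en-1-yl)-5-prenylbicyclo[3.3.1]non-3-ene-2,9-dione | CC(C)=CCC/C(C)=C/C[C@@H]1C[C@]2(CC=C(C)C)C(=O)[C@@H](C(=O)C=C2OC)[C@@]1(C)CCC=C(C)C | intermediate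
21 | 3-(trimethylsilyl) derivative of 20 | CC(C)=CCC/C(C)=C/C[C@@H]1C[C@]2(CC=C(C)C)C(=O)[C@@H](C(=O)C([Si](C)(C)C)=C2OC)[C@@]1(C)CCC=C(C)C | intermediate (not isolated)
22 | 1-prenyl-3-(trimethylsilyl) derivative of 20 | CC(C)=CCC/C(C)=C/C[C@@H]1C[C@]2(CC=C(C)C)C(=O)[C@@](CC=C(C)C)(C(=O)C([Si](C)(C)C)=C2OC)[C@@]1(C)CCC=C(C)C | intermediate (not isolated)
23 | 7-geranyl-4-methoxy-8-methyl-8-(4-methylpent-3-en-1-yl)-1,5-diprenylbicyclo[3.3.1]non-3-ene-2,9-dione | CC(C)=CCC/C(C)=C/C[C@@H]1C[C@]2(CC=C(C)C)C(=O)[C@@](CC=C(C)C)(C(=O)C=C2OC)[C@@]1(C)CCC=C(C)C | intermediate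
24 | 3-acetoxybenzoic acid | CC(=O)Oc1cccc(c1)C(=O)O | starting material
25 | 3-acetoxybenzoyl chloride | CC(=O)Oc1cccc(c1)C(Cl)=O | intermediate
26 | 3-(3-acetoxybenzoyl) derivative of 23 | CC(C)=CCC/C(C)=C/C[C@@H]1C[C@]2(CC=C(C)C)C(=O)[C@@](CC=C(C)C)(C(=O)C(C(=O)c3cccc(OC(C)=O)c3)=C2OC)[C@@]1(C)CCC=C(C)C | intermediate
27 | CNP0285073.1, (1S,5S,7R,8S)-7-geranyl-4-hydroxy-3-(3-hydroxybenzoyl)-8-methyl-8-(4-methylpent-3-en-1-yl)-1,5-diprenylbicyclo[3.3.1]non-3-ene-2,9-dione | CC(C)=CCC/C(C)=C/C[C@@H]1C[C@]2(CC=C(C)C)C(=O)[C@@](CC=C(C)C)(C(=O)C(C(=O)c3cccc(O)c3)=C2O)[C@@]1(C)CCC=C(C)C | target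

Total step count: 15
Longest linear sequence: 14 steps (steps 1–12, 14 and 15, from cyclopent-2-en-1-one); step 13 is a one-step side branch.

Steps most likely to fail

Step 9. The iodonium ylide may be diverted before the 1,2-shift (capture by methanol at C3, ring contraction, retro-aldol opening of the hydrindanol), or the ring bond C9–C5 may migrate in place of C9–C8. Fallback, setting out from 15 and coming back at 18: 15 would be O-methylated (Me3SiCHN2) to the vinylogous methyl ester F1 with the methoxy group on C4. Its α'-carbon C1 would be brominated through the lithium enolate (LiN(iPr)2, two equivalents, then N-bromosuccinimide) to the β-hydroxy α-bromo ketone F2. AgBF4 in CH2Cl2 would then abstract bromide while the C9–C8 bond shifts to C1 (silver-promoted semipinacol rearrangement of a halohydrin), which should give 18 directly, ready for step 11.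

Step 12. Deprotonation of the bridgehead next to the quaternary C8 may be incomplete, and SN2 capture of the congested bridgehead carbanion may be slow, so that O-alkylation or proton return competes. Fallback, setting out from 20 and coming back at 23: C3 would be silylated as in step 12 and 21 isolated. Bridgehead lithiation and quenching with I2 would give the bridgehead iodide F3. Radical allylation (allyltributylstannane, Et3B/air, benzene) would give the bridgehead allyl compound F4, cross-metathesis with 2-methylbut-2-ene (second-generation Grubbs catalyst) would turn the allyl into the prenyl group of 22, and Bu4NF would then give 23. The carbon–carbon bond is thus made through a bridgehead radical, which does not suffer from the steric demand of an SN2 step.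

Step 7. Regiocontrol may be lost because the equilibrated silyl enol ether carries some of the C5 isomer, and alkylation of the tetrasubstituted enolate by an unactivated homoallylic bromide may be slow enough to allow proton transfer and polyalkylation. Fallback, setting out from 7 and coming back at 12: the copper hydride reduction of step 5 would be stopped at the silyl enol ether 8, which would be trapped with dimethylmethyleneiminium iodide to give the Mannich base F5. N-Methylation (MeI) and elimination (NaHCO3) would give the α-methylene ketone F6. Conjugate reduction with LiBH(s-Bu)3 at −78 °C would generate the C8 enolate regiospecifically, and alkylation with 11 (HMPA) anti to the geranyl group would give 12.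

Further compounds
F1 | step 9 | cis-fused 2-geranyl-7a-hydroxy-4-methoxy-1-methyl-1-(4-methylpent-3-en-1-yl)-1,2,3,3a,7,7a-hexahydro-6H-inden-6-one | CC(C)=CCC/C(C)=C/C[C@@H]1C[C@H]2C(OC)=CC(=O)C[C@@]2(O)[C@@]1(C)CCC=C(C)C
F2 | step 9 | 7-bromo derivative of F1 (bromide on C1 of the core numbering, epimers at that carbon) | CC(C)=CCC/C(C)=C/C[C@@H]1C[C@H]2C(OC)=CC(=O)C(Br)[C@@]2(O)[C@@]1(C)CCC=C(C)C
F3 | step 12 | 1-iodo-3-(trimethylsilyl) derivative of 20 | CC(C)=CCC/C(C)=C/C[C@@H]1C[C@]2(CC=C(C)C)C(=O)[C@@](I)(C(=O)C([Si](C)(C)C)=C2OC)[C@@]1(C)CCC=C(C)C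
F4 | step 12 | 1-allyl-3-(trimethylsilyl) derivative of 20 | CC(C)=CCC/C(C)=C/C[C@@H]1C[C@]2(CC=C(C)C)C(=O)[C@@](CC=C)(C(=O)C([Si](C)(C)C)=C2OC)[C@@]1(C)CCC=C(C)C
F5 | step 7 | trans-2-[(dimethylamino)methyl]-3-geranylcyclopentan-1-one, (3S) | CC(C)=CCC/C(C)=C/C[C@@H]1CCC(=O)[C@H]1CN(C)C
F6 | step 7 | (3S)-3-geranyl-2-methylidenecyclopentan-1-one | CC(C)=CCC/C(C)=C/C[C@@H]1CCC(=O)C1=C
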